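**Plan**

1. Target locants are used throughout: aromatic C-1 to C-4 (CO2H on C-2, OH on C-3 and C-4), saturated ring C-5 (CH3) to C-8 (side chain), ring fusion C-4a/C-8a, side chain C-1′ to C-7′ (methines C-2′ and C-6′, oxygen on C-7′).
2. Retrosynthesis: the four aryl O–CH3 bonds and the tert-butyl ester C–O bond are cut last; then C-4′–C-5′, which divides the molecule into a tetralin bromide and the zinc reagent of the caffeate half; the tetralin half is cut at C-2–CO2, C-3′–C-4′, C-2′–CH3, C-8–C-8a and C-5–C-4a; the other half at the ester C–O bond.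
3. Forward: the aryl–C-5 bond is made first; the saturated ring then arises by a 6-exo Friedel–Crafts conjugate addition forming C-8–C-8a; methylation at C-2′, one-carbon extension and carboxylation at C-2 follow; the halves are joined at C-4′–C-5′ in the penultimate step and one deprotection ends the route.
4. Stereochemistry: C-5 from the chiral pyridine–oxazoline ligand of a redox-relay Heck reaction; C-8 and C-2′ both from one (R)-4-benzyloxazolidinone; C-6′ from commercial (S)-3-bromo-2-methylpropan-1-ol; the E-alkene from commercial (E)-3,4-dimethoxycinnamic acid.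
5. Feature that makes the key event possible: C-4′–C-5′ is a CH2–CH2 bond whose two carbons are non-stereogenic and are each separated from the functional ends by a methyl-bearing methine (C-2′ towards the tetralin ring, C-6′ towards the ester oxygen). The bromide carbon C-4′ is primary and unbranched at C-3′, and the zinc carbon C-5′ has its acyloxy group γ (on C-7′), so an alkyl–alkyl Negishi coupling can unite halves that already hold all four stereocentres, both rings and the caffeate ester.

Key step: step 14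

Assumption: the pyridine–oxazoline ligand is taken as the enantiomer that delivers the (R)-aldehyde from the (E)-alkenol in step 3.

Step 1
Reactants: 1 (R)-4-benzyloxazolidin-2-one
Product: 3 (R)-4-benzyl-3-(2-bromoacetyl)oxazolidin-2-one, via lithium oxazolidinide 2 (not isolated)
Conditions: n-BuLi, THF, −78 °C; then BrCH2COBr, −78 → 0 °C
Reagents that add atoms: bromoacetyl bromide, BrCC(Br)=O
Why: N-acylation of the lithiated oxazolidinone with an acid bromide is the standard loading of an Evans auxiliary and leaves its stereocentre untouched.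

Step 2
Reactants: 3 (R)-4-benzyl-3-(2-bromoacetyl)oxazolidin-2-one
Product: 4 diethyl {2-[(R)-4-benzyl-2-oxooxazolidin-3-yl]-2-oxoethyl}phosphonate
Conditions: P(OEt)3, neat, 100 °C
Reagents that add atoms: triethyl phosphite, CCOP(OCC)OCC
Why: Michaelis–Arbuzov reaction of a primary α-bromo imide should give the phosphonate with loss of bromoethane.

Step 3
Reactants: 5 (2,3-dimethoxyphenyl)boronic acid; 6 (E)-pent-3-en-1-ol
Product: 7 (R)-4-(2,3-dimethoxyphenyl)pentanal
Conditions: Pd(MeCN)2(OTs)2 (6 mol %), Cu(OTf)2 (6 mol %), 4-tert-butyl-2-[5-(trifluoromethyl)pyridin-2-yl]-4,5-dihydrooxazole (13 mol %, the antipode that gives 7), O2 (1 atm), 3 Å MS, DMF, rt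
Reagents that add atoms: none
Why: Enantioselective redox-relay oxidative Heck arylation of a homoallylic alcohol: aryl–palladium adds with the aryl group at the alkene carbon remote from the hydroxyl, palladium then walks along the chain by β-hydride elimination and reinsertion and leaves as the aldehyde, and the chiral ligand selects the alkene face and so sets C-5 as R.

Step 4
Reactants: 7 (R)-4-(2,3-dimethoxyphenyl)pentanal; 4 diethyl {2-[(R)-4-benzyl-2-oxooxazolidin-3-yl]-2-oxoethyl}phosphonate
Product: 8 (R)-4-benzyl-3-[(R,E)-6-(2,3-dimethoxyphenyl)hept-2-enoyl]oxazolidin-2-one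
Conditions: LiCl, i-Pr2NEt, MeCN, rt
Reagents that add atoms: none
Why: Horner–Wadsworth–Emmons olefination under Masamune–Roush conditions should give the E-enoyl imide from an enolisable aldehyde without strong base, the remote C-5 centre being unaffected.

Step 5
Reactants: 8 (R)-4-benzyl-3-[(R,E)-6-(2,3-dimethoxyphenyl)hept-2-enoyl]oxazolidin-2-one
Product: 9 (R)-4-benzyl-3-{2-[(1S,4R)-5,6-dimethoxy-4-methyl-1,2,3,4-tetrahydronaphthalen-1-yl]acetyl}oxazolidin-2-one
Conditions: Me2AlCl (2.5 equiv), CH2Cl2 (0.01 M), −78 → −20 °C; aq. HCl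
Reagents that add atoms: none
Why: Lewis-acid-promoted intramolecular Friedel–Crafts conjugate addition (6-exo-trig) under Evans chelate control: the arene carbon para to the C-3 methoxy group (the future C-8a, the only free position ortho to the tether) attacks the β-carbon of the aluminium-chelated s-cis enoyl imide on the face away from the benzyl group, which sets C-8 as S, and the ring's preference for a pseudoaxial C-8 substituent (peri strain to H-1) and a pseudoaxial C-5 methyl (strain to the C-4 methoxy group) favours the same 5,8-trans isomer.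

Step 6
Reactants: 9 (R)-4-benzyl-3-{2-[(1S,4R)-5,6-dimethoxy-4-methyl-1,2,3,4-tetrahydronaphthalen-1-yl]acetyl}oxazolidin-2-one
Product: 11 (R)-4-benzyl-3-{(R)-2-[(1S,4R)-5,6-dimethoxy-4-methyl-1,2,3,4-tetrahydronaphthalen-1-yl]propanoyl}oxazolidin-2-one, via sodium enolate 10 (not isolated)
Conditions: NaHMDS, THF, −78 °C; then MeI, −78 → −40 °C
Reagents that add atoms: iodomethane, CI
Why: Evans asymmetric alkylation: the chelated Z-enolate is methylated on the face opposite the benzyl group of the (R)-auxiliary, giving the R descriptor at this stage, which is the S-configured C-2′ of the target once the CIP priorities change on chain extension.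

Step 7
Reactants: 11 (R)-4-benzyl-3-{(R)-2-[(1S,4R)-5,6-dimethoxy-4-methyl-1,2,3,4-tetrahydronaphthalen-1-yl]propanoyl}oxazolidin-2-one
Product: 12 (R)-2-[(1S,4R)-5,6-dimethoxy-4-methyl-1,2,3,4-tetrahydronaphthalen-1-yl]propan-1-ol
Conditions: LiBH4, H2O (1 equiv), Et2O, 0 °C
Reagents that add atoms: none
Why: Reductive removal of the auxiliary with lithium borohydride should give the primary alcohol and return the oxazolidinone without enolising the α-stereocentre.

Step 8
Reactants: 12 (R)-2-[(1S,4R)-5,6-dimethoxy-4-methyl-1,2,3,4-tetrahydronaphthalen-1-yl]propan-1-ol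
Product: 13 (R)-2-[(1S,4R)-5,6-dimethoxy-4-methyl-1,2,3,4-tetrahydronaphthalen-1-yl]propanal
Conditions: Dess–Martin periodinane, CH2Cl2, 0 °C → rt
Reagents that add atoms: none
Why: Dess–Martin oxidation should give the α-branched aldehyde under near-neutral conditions that do not epimerise C-2′.

Step 9
Reactants: 13 (R)-2-[(1S,4R)-5,6-dimethoxy-4-methyl-1,2,3,4-tetrahydronaphthalen-1-yl]propanal
Product: 14 (1S,4R)-1-[(S)-but-3-en-2-yl]-5,6-dimethoxy-4-methyl-1,2,3,4-tetrahydronaphthalene
Conditions: Ph3PCH3Br, KHMDS, THF, 0 °C; then 13, −78 → 0 °C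
Reagents that add atoms: methyltriphenylphosphonium bromide, C[P+](c1ccccc1)(c1ccccc1)c1ccccc1.[Br-]
Why: Wittig methylenation with the unstabilised ylide at low temperature adds C-4′ faster than the α-stereocentre can enolise.

Step 10
Reactants: 14 (1S,4R)-1-[(S)-but-3-en-2-yl]-5,6-dimethoxy-4-methyl-1,2,3,4-tetrahydronaphthalene
Product: 16 tert-butyl (5R,8S)-8-[(S)-but-3-en-2-yl]-3,4-dimethoxy-5-methyl-5,6,7,8-tetrahydronaphthalene-2-carboxylate, via aryllithium 15 (not isolated)
Conditions: n-BuLi, TMEDA, Et2O, 0 °C → rt; then Boc2O, THF, −78 °C → rt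
Reagents that add atoms: di-tert-butyl dicarbonate, CC(C)(C)OC(=O)OC(=O)OC(C)(C)C
Why: Directed ortho-metalation: the methoxy group that becomes the C-3 oxygen directs lithiation to its only free ortho position (the future C-2), and acylation of the aryllithium with Boc2O should give the tert-butyl ester directly.

Step 11
Reactants: 16 tert-butyl (5R,8S)-8-[(S)-but-3-en-2-yl]-3,4-dimethoxy-5-methyl-5,6,7,8-tetrahydronaphthalene-2-carboxylate
Product: 18 tert-butyl (5R,8S)-8-[(S)-4-hydroxybutan-2-yl]-3,4-dimethoxy-5-methyl-5,6,7,8-tetrahydronaphthalene-2-carboxylate, via alkylborane 17 (not isolated)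
Conditions: 9-BBN, THF, 0 °C → rt; then NaOH (aq), H2O2, 0 °C → rt
Reagents that add atoms: hydrogen peroxide, OO
Why: Anti-Markovnikov hydroboration of the monosubstituted alkene with 9-BBN followed by oxidation should give the primary alcohol, the tert-butyl ester and aryl ethers being inert and no stereocentre being formed.

Step 12
Reactants: 18 tert-butyl (5R,8S)-8-[(S)-4-hydroxybutan-2-yl]-3,4-dimethoxy-5-methyl-5,6,7,8-tetrahydronaphthalene-2-carboxylate
Product: 19 tert-butyl (5R,8S)-8-[(S)-4-bromobutan-2-yl]-3,4-dimethoxy-5-methyl-5,6,7,8-tetrahydronaphthalene-2-carboxylate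
Conditions: CBr4, PPh3, CH2Cl2, 0 °C
Reagents that add atoms: carbon tetrabromide, BrC(Br)(Br)Br
Why: Appel bromination converts the primary alcohol into the primary bromide under neutral conditions.

Step 13
Reactants: 20 (E)-3-(3,4-dimethoxyphenyl)acrylic acid; 21 (S)-3-bromo-2-methylpropan-1-ol
Product: 22 (S)-3-bromo-2-methylpropyl (E)-3-(3,4-dimethoxyphenyl)acrylate
Conditions: DCC, DMAP (cat.), CH2Cl2, 0 °C → rt
Reagents that add atoms: none
Why: Steglich esterification acylates the primary alcohol without touching the C–Br bond, the stereocentre or the E-alkene.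

Step 14
Reactants: 22 (S)-3-bromo-2-methylpropyl (E)-3-(3,4-dimethoxyphenyl)acrylate; 19 tert-butyl (5R,8S)-8-[(S)-4-bromobutan-2-yl]-3,4-dimethoxy-5-methyl-5,6,7,8-tetrahydronaphthalene-2-carboxylate
Product: 24 tert-butyl (5R,8S)-8-[(2S,6R)-7-{[(E)-3-(3,4-dimethoxyphenyl)acryloyl]oxy}-6-methylheptan-2-yl]-3,4-dimethoxy-5-methyl-5,6,7,8-tetrahydronaphthalene-2-carboxylate, via alkylzinc bromide 23 (not isolated)
Conditions: 22, Zn dust, LiCl, THF, 50 °C; then 19, Pd-PEPPSI-IPr (2 mol %), THF/NMP (2:1), rt
Reagents that add atoms: none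
Why: Palladium–NHC-catalysed alkyl–alkyl Negishi cross-coupling: zinc inserts into the C–Br bond of 22, Pd(0) adds oxidatively to the primary C–Br bond of 19 in an SN2-type step, the alkyl group passes from zinc to palladium and C(sp3)–C(sp3) reductive elimination forms C-4′–C-5′. The closest known reaction type is the room-temperature coupling of unactivated primary alkyl bromides with functionalised alkylzinc halides under bulky NHC–palladium catalysis. No ring is closed and no stereocentre is created; C-6′ is β to the metal but should keep its configuration because reductive elimination from the NHC complex outruns β-hydride elimination, and C-2′, C-5 and C-8 are remote and non-acidic. The step needs chemoselectivity for cross-coupling over β-hydride elimination and over attack on the two esters and the enoate; the substrate secures this because the bromide carbon is primary and unbranched at C-3′, the zinc carbon has no β-leaving group (the acyloxy group is γ), and alkylzinc halides do not add to tert-butyl or cinnamate esters without copper.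

Step 15
Reactants: 24 tert-butyl (5R,8S)-8-[(2S,6R)-7-{[(E)-3-(3,4-dimethoxyphenyl)acryloyl]oxy}-6-methylheptan-2-yl]-3,4-dimethoxy-5-methyl-5,6,7,8-tetrahydronaphthalene-2-carboxylate
Product: 25 (5R,8S)-8-[(2S,6R)-7-{[(E)-3-(3,4-dihydroxyphenyl)acryloyl]oxy}-6-methylheptan-2-yl]-3,4-dihydroxy-5-methyl-5,6,7,8-tetrahydronaphthalene-2-carboxylic acid
Conditions: BBr3 (10 equiv), CH2Cl2, −78 → 0 °C; then H2O
Reagents that add atoms: none
Why: Boron tribromide ether cleavage should remove the four aryl methyl groups (as bromomethane) and the tert-butyl group (via its cation) at low temperature, while the side-chain ester of a β-branched primary alcohol is much slower in alkyl–oxygen cleavage, and hydrolysis on work-up releases both catechols and the acid.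

**Compound list**

1 | (R)-4-benzyloxazolidin-2-one | O=C1N[C@H](Cc2ccccc2)CO1 | starting material
2 | lithium (R)-4-benzyl-2-oxooxazolidin-3-ide | [Li]N1[C@H](Cc2ccccc2)COC1=O | intermediate
3 | (R)-4-benzyl-3-(2-bromoacetyl)oxazolidin-2-one | O=C(CBr)N1[C@H](Cc2ccccc2)COC1=O | intermediate
4 | diethyl {2-[(R)-4-benzyl-2-oxooxazolidin-3-yl]-2-oxoethyl}phosphonate | CCOP(=O)(OCC)CC(=O)N1[C@H](Cc2ccccc2)COC1=O | intermediate
5 | (2,3-dimethoxyphenyl)boronic acid | COc1cccc(B(O)O)c1OC | starting material
6 | (E)-pent-3-en-1-ol | C/C=C/CCO | starting material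
7 | (R)-4-(2,3-dimethoxyphenyl)pentanal | O=CCC[C@@H](C)c1cccc(OC)c1OC | intermediate
8 | (R)-4-benzyl-3-[(R,E)-6-(2,3-dimethoxyphenyl)hept-2-enoyl]oxazolidin-2-one | O=C(/C=C/CC[C@@H](C)c1cccc(OC)c1OC)N1[C@H](Cc2ccccc2)COC1=O | intermediate
9 | (R)-4-benzyl-3-{2-[(1S,4R)-5,6-dimethoxy-4-methyl-1,2,3,4-tetrahydronaphthalen-1-yl]acetyl}oxazolidin-2-one | O=C(C[C@@H]1CC[C@@H](C)c2c1ccc(OC)c2OC)N1[C@H](Cc2ccccc2)COC1=O | intermediate
10 | sodium (Z)-1-[(R)-4-benzyl-2-oxooxazolidin-3-yl]-2-[(1S,4R)-5,6-dimethoxy-4-methyl-1,2,3,4-tetrahydronaphthalen-1-yl]ethen-1-olate | [Na+].[O-]/C(=C\[C@@H]1CC[C@@H](C)c2c1ccc(OC)c2OC)N1[C@H](Cc2ccccc2)COC1=O | intermediate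
11 | (R)-4-benzyl-3-{(R)-2-[(1S,4R)-5,6-dimethoxy-4-methyl-1,2,3,4-tetrahydronaphthalen-1-yl]propanoyl}oxazolidin-2-one | O=C([C@H](C)[C@@H]1CC[C@@H](C)c2c1ccc(OC)c2OC)N1[C@H](Cc2ccccc2)COC1=O | intermediate
12 | (R)-2-[(1S,4R)-5,6-dimethoxy-4-methyl-1,2,3,4-tetrahydronaphthalen-1-yl]propan-1-ol | OC[C@H](C)[C@@H]1CC[C@@H](C)c2c1ccc(OC)c2OC | intermediate
13 | (R)-2-[(1S,4R)-5,6-dimethoxy-4-methyl-1,2,3,4-tetrahydronaphthalen-1-yl]propanal | O=C[C@H](C)[C@@H]1CC[C@@H](C)c2c1ccc(OC)c2OC | intermediate
14 | (1S,4R)-1-[(S)-but-3-en-2-yl]-5,6-dimethoxy-4-methyl-1,2,3,4-tetrahydronaphthalene | C=C[C@H](C)[C@@H]1CC[C@@H](C)c2c1ccc(OC)c2OC | intermediate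
15 | [(5R,8S)-8-[(S)-but-3-en-2-yl]-3,4-dimethoxy-5-methyl-5,6,7,8-tetrahydronaphthalen-2-yl]lithium | C=C[C@H](C)[C@@H]1CC[C@@H](C)c2c1cc([Li])c(OC)c2OC | intermediate
16 | tert-butyl (5R,8S)-8-[(S)-but-3-en-2-yl]-3,4-dimethoxy-5-methyl-5,6,7,8-tetrahydronaphthalene-2-carboxylate | C=C[C@H](C)[C@@H]1CC[C@@H](C)c2c1cc(C(=O)OC(C)(C)C)c(OC)c2OC | intermediate
17 | tert-butyl (5R,8S)-8-[(S)-4-(9-borabicyclo[3.3.1]nonan-9-yl)butan-2-yl]-3,4-dimethoxy-5-methyl-5,6,7,8-tetrahydronaphthalene-2-carboxylate | C(C[C@H](C)[C@@H]1CC[C@@H](C)c2c1cc(C(=O)OC(C)(C)C)c(OC)c2OC)B1C2CCCC1CCC2 | intermediate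
18 | tert-butyl (5R,8S)-8-[(S)-4-hydroxybutan-2-yl]-3,4-dimethoxy-5-methyl-5,6,7,8-tetrahydronaphthalene-2-carboxylate | OCC[C@H](C)[C@@H]1CC[C@@H](C)c2c1cc(C(=O)OC(C)(C)C)c(OC)c2OC | intermediate
19 | tert-butyl (5R,8S)-8-[(S)-4-bromobutan-2-yl]-3,4-dimethoxy-5-methyl-5,6,7,8-tetrahydronaphthalene-2-carboxylate | BrCC[C@H](C)[C@@H]1CC[C@@H](C)c2c1cc(C(=O)OC(C)(C)C)c(OC)c2OC | intermediate
20 | (E)-3-(3,4-dimethoxyphenyl)acrylic acid | COc1ccc(/C=C/C(=O)O)cc1OC | starting material
21 | (S)-3-bromo-2-methylpropan-1-ol | C[C@H](CBr)CO | starting material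
22 | (S)-3-bromo-2-methylpropyl (E)-3-(3,4-dimethoxyphenyl)acrylate | C[C@H](CBr)COC(=O)/C=C/c1ccc(OC)c(OC)c1 | intermediate
23 | bromo{(S)-3-[(E)-3-(3,4-dimethoxyphenyl)acryloyloxy]-2-methylpropyl}zinc | C[C@H](C[Zn]Br)COC(=O)/C=C/c1ccc(OC)c(OC)c1 | intermediate
24 | tert-butyl (5R,8S)-8-[(2S,6R)-7-{[(E)-3-(3,4-dimethoxyphenyl)acryloyl]oxy}-6-methylheptan-2-yl]-3,4-dimethoxy-5-methyl-5,6,7,8-tetrahydronaphthalene-2-carboxylate | C[C@H](CCC[C@H](C)[C@@H]1CC[C@@H](C)c2c1cc(C(=O)OC(C)(C)C)c(OC)c2OC)COC(=O)/C=C/c1ccc(OC)c(OC)c1 | intermediate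
25 | (5R,8S)-8-[(2S,6R)-7-{[(E)-3-(3,4-dihydroxyphenyl)acryloyl]oxy}-6-methylheptan-2-yl]-3,4-dihydroxy-5-methyl-5,6,7,8-tetrahydronaphthalene-2-carboxylic acid | C[C@H](CCC[C@H](C)[C@@H]1CC[C@@H](C)c2c1cc(C(=O)O)c(O)c2O)COC(=O)/C=C/c1ccc(O)c(O)c1 | target

Total step count: 15
Longest linear sequence: 13 steps (1, 2, 4–12, 14, 15; 12 steps counted from boronic acid 5)

**Steps most likely to fail**

Step 5. The dimethoxyarene may be too weak a nucleophile for the β-substituted enoyl imide, so that ring closure is slow and oligomerisation or Lewis-acid demethylation competes; reaction through a non-chelated conformer would erode facial selectivity. The fallback sets out from aldehyde 7 and closes the ring by acylation instead. Pinnick oxidation (NaClO2, NaH2PO4, 2-methyl-2-butene) should give (R)-4-(2,3-dimethoxyphenyl)pentanoic acid F1. Friedel–Crafts acylation with Eaton's reagent should give (R)-5,6-dimethoxy-4-methyl-3,4-dihydronaphthalen-1(2H)-one F2. Horner–Wadsworth–Emmons olefination with triethyl phosphonoacetate and NaH should give ethyl (E)-2-[(R)-5,6-dimethoxy-4-methyl-3,4-dihydronaphthalen-1(2H)-ylidene]acetate F3. Copper hydride conjugate reduction with a chiral bisphosphine and a silane sets C-8 under catalyst control and should give ethyl 2-[(1S,4R)-5,6-dimethoxy-4-methyl-1,2,3,4-tetrahydronaphthalen-1-yl]acetate F4; the catalyst has to override the ring's kinetic preference for the cis isomer. Saponification should give 2-[(1S,4R)-5,6-dimethoxy-4-methyl-1,2,3,4-tetrahydronaphthalen-1-yl]acetic acid F5, and its pivaloyl mixed anhydride acylates lithium oxazolidinide 2. The route is rejoined at compound 9.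

Step 15. Demethylation may not stop at the intended bonds: bromide attack can cleave the side-chain ester, or the hindered C-4 methyl ether may be cleaved incompletely. The fallback sets out from bromide 19 and alcohol 21 and attaches the caffeoyl group after deprotection, enzymatically. Silylation of 21 (TBSCl, imidazole) should give (S)-(3-bromo-2-methylpropoxy)(tert-butyl)dimethylsilane F6. Zinc insertion should give bromo[(S)-3-(tert-butyldimethylsilyloxy)-2-methylpropyl]zinc F7. Negishi coupling with 19 as in step 14 should give tert-butyl (5R,8S)-8-[(2S,6R)-7-(tert-butyldimethylsilyloxy)-6-methylheptan-2-yl]-3,4-dimethoxy-5-methyl-5,6,7,8-tetrahydronaphthalene-2-carboxylate F8. Boron tribromide, now with no sensitive ester present, should give (5R,8S)-3,4-dihydroxy-8-[(2S,6R)-7-hydroxy-6-methylheptan-2-yl]-5-methyl-5,6,7,8-tetrahydronaphthalene-2-carboxylic acid F9. A lipase (immobilised Candida antarctica lipase B) with vinyl caffeate in tert-butyl methyl ether/THF should acylate only the primary aliphatic hydroxyl, not the phenols. The route comes back at target 25.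

Step 14. Zinc insertion into 22 may be slow, the organozinc 23 may decompose (1,3-elimination with loss of carboxylate, or protonation), or β-hydride elimination at palladium may divert 19 to reduced or eliminated material and homocoupling. The fallback sets out from alkene 16 and bromo ester 22 and places the metal on the tetralin half. Hydroboration of 16 with 9-BBN gives alkylborane 17, which is coupled directly with 22 in a nickel-catalysed alkyl–alkyl Suzuki–Miyaura reaction (NiCl2·glyme, trans-N,N′-dimethylcyclohexane-1,2-diamine, KOt-Bu, i-BuOH, dioxane, rt). Its radical-type oxidative addition tolerates the β-branched bromide, and the alkoxide is bound as the borate. The route is rejoined at compound 24; no compound outside the list is made (F0).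

**Further compounds**

F1 | step 5 | (R)-4-(2,3-dimethoxyphenyl)pentanoic acid | O=C(O)CC[C@@H](C)c1cccc(OC)c1OC
F2 | step 5 | (R)-5,6-dimethoxy-4-methyl-3,4-dihydronaphthalen-1(2H)-one | O=C1CC[C@@H](C)c2c1ccc(OC)c2OC
F3 | step 5 | ethyl (E)-2-[(R)-5,6-dimethoxy-4-methyl-3,4-dihydronaphthalen-1(2H)-ylidene]acetate | CCOC(=O)/C=C1\CC[C@@H](C)c2c1ccc(OC)c2OC
F4 | step 5 | ethyl 2-[(1S,4R)-5,6-dimethoxy-4-methyl-1,2,3,4-tetrahydronaphthalen-1-yl]acetate | CCOC(=O)C[C@@H]1CC[C@@H](C)c2c1ccc(OC)c2OC
F5 | step 5 | 2-[(1S,4R)-5,6-dimethoxy-4-methyl-1,2,3,4-tetrahydronaphthalen-1-yl]acetic acid | O=C(O)C[C@@H]1CC[C@@H](C)c2c1ccc(OC)c2OC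
F0 | step 14 | none | none
F6 | step 15 | (S)-(3-bromo-2-methylpropoxy)(tert-butyl)dimethylsilane | C[C@H](CBr)CO[Si](C)(C)C(C)(C)C
F7 | step 15 | bromo[(S)-3-(tert-butyldimethylsilyloxy)-2-methylpropyl]zinc | C[C@H](C[Zn]Br)CO[Si](C)(C)C(C)(C)C
F8 | step 15 | tert-butyl (5R,8S)-8-[(2S,6R)-7-(tert-butyldimethylsilyloxy)-6-methylheptan-2-yl]-3,4-dimethoxy-5-methyl-5,6,7,8-tetrahydronaphthalene-2-carboxylate | C[C@H](CCC[C@H](C)[C@@H]1CC[C@@H](C)c2c1cc(C(=O)OC(C)(C)C)c(OC)c2OC)CO[Si](C)(C)C(C)(C)C
F9 | step 15 | (5R,8S)-3,4-dihydroxy-8-[(2S,6R)-7-hydroxy-6-methylheptan-2-yl]-5-methyl-5,6,7,8-tetrahydronaphthalene-2-carboxylic acid | C[C@H](CCC[C@H](C)[C@@H]1CC[C@@H](C)c2c1cc(C(=O)O)c(O)c2O)CO
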